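## Structural features

Locants are written C1(A) to C8a(A) for the 1-methoxy-6-methylnaphthalene-3,8-diol half (unit A) and C1(B) to C8a(B) for the 5-methoxy-2-methylnaphthalene-4,6-diol half (unit B).

The target is an unsymmetrical binaphthalene in which C4(A) is bonded to C1(B). In unit A, ring P (C1, C2, C3, C4, C4a, C8a) carries OMe at C1, H at C2, OH at C3 and the biaryl bond at C4; the fused benzo ring carries OH at C8 (peri to the C1 methoxy group) and CH3 at C6. In unit B, ring R (C1 to C4, C4a, C8a) carries the biaryl bond, CH3 at C2 and OH at C4, and ring Q carries OMe at C5 and OH at C6. There is no stereocentre. The only stereogenic element is the biaryl axis, flanked by the C3(A) oxygen, the C5(A) peri hydrogen, the C2(B) methyl group and the C8(B) peri hydrogen. The four free naphthol hydroxyls sit on very electron-rich rings and are prone to air oxidation, so they should stay masked until a neutral last step. The real difficulties are the hindered, tetra-ortho-substituted biaryl bond and the oxygen pattern: C1(A) methylated next to a free C3(A) hydroxyl in the same resorcinol ring, and C5(B) methylated between two free hydroxyls. The key step exploits ring P: C1 can come from a ketene carbon, C2–C3 from an oxygenated alkyne and C4 from a benzylic carbon that already carries unit B. The biaryl bond is therefore first made as an sp2–sp3 bond, and the two ring-P oxygens arrive differently substituted.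

## Logic of the disconnections

**32 to 29.** The three O–benzyl bonds at C8(A), C4(B) and C6(B), the O–Si bond at C3(A) and the O–CH3 bond at C1(A) are cut in turn, leading back through 31 and 30 to 29. This keeps every sensitive naphthol masked until a neutral hydrogenolysis and reduces the methylation problem to a single free hydroxyl. The demand is that 29 already has its two ring-P oxygens differentiated and that silicon, benzyl and methyl are removable independently.

**29 to 22 and 26.** Bonds C1(A)–C2(A) and C3(A)–C4(A) are cut and the C1(A)–C4(A) bond of a four-membered ring is restored. Ring P disappears, the hindered biaryl bond becomes an ordinary sp3–sp2 bond, and the two oxygens are traced to two different components. The forward step must open 22 at its C(=O)–CH bond, take up 26 with its CH carbon at the ketene carbon, and close through the benzylic carbon.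

**22 to 20 and 16.** Bonds C4(A)–C4a(A) and C1(A)–C8a(A) are cut (retro-[2+2] of an aryne with a ketene silyl acetal). This splits the molecule into two halves of similar size. The forward step needs the nucleophilic carbon of 16 to attack the aryne carbon meta to the benzyloxy group. It also needs an aryne source that leaves the silyl acetal intact, which is why 20 is an ortho-iodoaryl triflate activated by halogen–lithium exchange and not a silylaryl triflate activated by fluoride.

**26 to 23.** The O–Si and C–O bonds are cut. The demand is O-silylation (not C-silylation) of an ynolate.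

**20 to 17.** The O–S bond, one O–benzyl bond and the C–I bond are cut, through 19 and 18. Symmetrical 17 removes all regiochemical questions except iodination between the two hydroxyls; the mono-benzylation is statistical.

**16 to 14.** The O–Si bond is cut to give 15, then the bond between C1(B) and the side-chain CH2 (the future C4(A)–C1(B) bond) is cut to give 14 and an acetate enolate equivalent. The hindered biaryl bond is thus made as an sp2–sp3 cross-coupling. The demand is coupling at a di-ortho-substituted aryl bromide.

**14 to 12.** The O–benzyl bond at C4(B) and the C–Br bond at C1(B) are cut, through 13. Bromination must go para to the free hydroxyl of 12 and not into ring Q, so it is placed before benzylation.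

**12 to 9 and 10.** Ring R is cut at C2(B)–C3(B) (aldol condensation) and at C1(B)–C8a(B) and C4(B)–C4a(B) (insertion of an aryne into a C–C bond of 10). The whole ring with its methyl and hydroxyl groups comes from 10 in one flask. The demands are aryne regiochemistry (acetyl next to the methoxy group) and the right direction of the aldol closure.

**9 to 1.** The O–S bond, the C–Si bond, the carbamate and finally the aryl C–O bond are cut, through 8, 7, 4 and 3. The demand is metalation between the carbamate and the methoxy group in the presence of a benzyl ether.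

## Other disconnections considered

**Alternative 1:** The same two bonds to the benzo ring of unit A, C4(A)–C4a(A) and C1(A)–C8a(A), are cut, but on an open-chain partner. The aryne from 3-(benzyloxy)-5-methyl-2-(trimethylsilyl)phenyl trifluoromethanesulfonate A3 would insert into the bond between the α-carbon and the acetyl group of methyl 2-[4,6-bis(benzyloxy)-5-methoxy-2-methylnaphthalen-1-yl]-3-oxobutanoate A2 (one acylation from 15). This gives methyl 2-[2-acetyl-3-(benzyloxy)-5-methylphenyl]-2-[4,6-bis(benzyloxy)-5-methoxy-2-methylnaphthalen-1-yl]acetate A1. Ring P then closes in a separate Claisen-type step (bond C2(A)–C3(A)) to 8-(benzyloxy)-4-[4,6-bis(benzyloxy)-5-methoxy-2-methylnaphthalen-1-yl]-6-methylnaphthalene-1,3-diol A4.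
- In favour: aryne acyl-alkylation is a known reaction class, it needs neither light nor an ynol ether, and it uses the same directing benzyloxy group and the same sp3-first construction of the biaryl bond. On precedent for the ring-forming chemistry it is the better plan.
- Against: the nucleophile is a fully substituted enolate next to the 2-methylnaphthyl group, so C-arylation passes through a quaternary carbon and competes with O-arylation and simple protonation. Both ring-P oxygens of A4 arrive as free hydroxyls, so the C1-methyl/C3-free pattern must be won afterwards by a selective protection.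
- Comparison: structurally the two plans treat the axis identically. Mechanistically alternative 1 uses two known polar steps against one unprecedented cascade. Step economy is about equal; the chosen plan is ahead only because oxygen differentiation is part of the C–C bond formation.

**Alternative 2:** Ring P is cut only at C4(A)–C4a(A), after the benzo ring of unit A has been taken back to a cyclohexanedione oxidation level. Hydroxide would open the pyranone ring of 2-{[4,6-bis(benzyloxy)-5-methoxy-2-methylnaphthalen-1-yl]methyl}-7-methyl-7,8-dihydro-4H-chromene-4,5(6H)-dione A6 to an enolised tetraketone. Its benzylic carbon condenses with the ring carbonyl to give 5-[4,6-bis(benzyloxy)-5-methoxy-2-methylnaphthalen-1-yl]-6,8-dihydroxy-3-methyl-3,4-dihydronaphthalen-1(2H)-one A5.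
- In favour: no aryne, no photochemistry, cheap carbonyl components. In A5 the C1(A) hydroxyl is chelated to the ketone, so the C3(A) hydroxyl can be masked first and C1(A) methylated afterwards. On oxygen differentiation it equals the chosen plan, and each single reaction type is probably more reliable.
- Against: the attacking carbon carries bulky unit B and the acceptor is a poorly electrophilic vinylogous acid carbonyl. The saturated ring of A5 must later be dehydrogenated to the C8(A) naphthol in the presence of benzyl ethers and an electron-rich biaryl. A6 needs its own multi-step assembly from 15.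
- Comparison: the same sp3-first idea, ordinary condensations in place of one uncertain cascade, but clearly worse step economy (pyranone assembly, ring transformation, protection, methylation, aromatisation, deprotection).

**Alternative 3:** The cut is moved into unit B: bonds C1(B)–C2(B) and C3(B)–C4(B) of ring R. The anion of 6-(benzyloxy)-3-[3,8-bis(benzyloxy)-1-methoxy-6-methylnaphthalen-4-yl]-7-methoxy-2-benzofuran-1(3H)-one A8 would add to the β-carbon of tert-butyl (E)-but-2-enoate A9. The ester enolate would attack the lactone carbonyl, and acidic work-up would dehydrate to tert-butyl 6-(benzyloxy)-1-[3,8-bis(benzyloxy)-1-methoxy-6-methylnaphthalen-4-yl]-4-hydroxy-5-methoxy-2-methylnaphthalene-3-carboxylate A7.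
- In favour: anionic phthalide annulation is a known class, and one step installs ring R with its methyl group and a free C4(B) hydroxyl. The biaryl bond again starts as a bond to an sp3 carbon, which equals the chosen plan. Unit B needs no aryne chemistry, which is better.
- Against: A8 presupposes a complete unit A naphthalene, already differentiated at C1 and C3 and metalated at C4, so the ring-P problem is only moved. The Michael addition must build a fully substituted carbon beside the naphthyl group and is prone to reversal. The ester of A7 costs an extra cleavage and decarboxylation.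
- Comparison: the same final substitution; a known polar annulation (advantage on precedent) with a higher steric demand; worse step economy because unit A must be made separately and the ester removed.

Key step: step 15

Assumption: the target is drawn without an axial descriptor, so the hindered biaryl axis is made as the racemate. Compound 1 is the commercial benzyl ether of vanillin; 10, 17 and 23 are commercial.

## Route

Step 1
Reactants: 1 4-(benzyloxy)-3-methoxybenzaldehyde
Product: 3 4-(benzyloxy)-3-methoxyphenol, via aryl formate 2 (not isolated)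
Conditions: mCPBA, CH2Cl2, 0 °C to rt; aq NaHCO3 wash; then K2CO3 (cat.), MeOH, rt
Reagents that add atoms: 3-chloroperoxybenzoic acid, OOC(=O)c1cccc(Cl)c1
Why: Baeyer–Villiger (Dakin-type) oxidation: the electron-rich aryl group migrates to give the formate, and methanolysis frees the phenol; benzyl and methyl ethers are inert.

Step 2
Reactants: 3 4-(benzyloxy)-3-methoxyphenol
Product: 4 4-(benzyloxy)-3-methoxyphenyl propan-2-ylcarbamate
Conditions: i-PrNCO, Et3N (cat.), CH2Cl2, rt
Reagents that add atoms: 2-isocyanatopropane, CC(C)N=C=O
Why: Base-catalysed addition of the phenol to the isocyanate gives an N-isopropyl carbamate, a strong ortho-directing group that can later be removed under mild, fluoride-free base.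

Step 3
Reactants: 4 4-(benzyloxy)-3-methoxyphenyl propan-2-ylcarbamate
Product: 7 4-(benzyloxy)-3-methoxy-2-(trimethylsilyl)phenyl propan-2-ylcarbamate, via N-silyl carbamate 5 (not isolated), via N-silyl C-silyl carbamate 6 (not isolated)
Conditions: TBSOTf, TMEDA, Et2O, 0 °C to rt; n-BuLi, TMEDA, −78 °C; TMSCl, −78 °C to rt; aq NaHSO4
Reagents that add atoms: chlorotrimethylsilane, C[Si](C)(C)Cl; tert-butyldimethylsilyl trifluoromethanesulfonate, CC(C)(C)[Si](C)(C)OS(=O)(=O)C(F)(F)F (its silyl group is carried only by 5 and 6)
Why: Directed ortho-metalation: transient N-silylation blocks N–H deprotonation, the position between carbamate and methoxy group is lithiated by cooperative direction and trapped by TMSCl, and the N-silyl group is lost on acidic work-up. At −78 °C ring lithiation should outrun metalation of the benzylic CH2 of the ether.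

Step 4
Reactants: 7 4-(benzyloxy)-3-methoxy-2-(trimethylsilyl)phenyl propan-2-ylcarbamate
Product: 9 4-(benzyloxy)-3-methoxy-2-(trimethylsilyl)phenyl trifluoromethanesulfonate, via silylphenol 8 (not isolated)
Conditions: DBU, Et2NH, MeCN, 40 °C; then PhNTf2, rt
Reagents that add atoms: N-phenylbis(trifluoromethanesulfonimide), O=S(=O)(N(c1ccccc1)S(=O)(=O)C(F)(F)F)C(F)(F)F
Why: E1cB cleavage of the N–H carbamate (the isocyanate is trapped by Et2NH as a urea) releases the phenoxide, which is triflated in the same flask; the aryl C–Si bond survives these fluoride-free conditions.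

Step 5
Reactants: 9 4-(benzyloxy)-3-methoxy-2-(trimethylsilyl)phenyl trifluoromethanesulfonate; 10 pentane-2,4-dione (acetylacetone)
Product: 12 7-(benzyloxy)-8-methoxy-3-methylnaphthalen-1-ol, via diketone 11 (not isolated)
Conditions: CsF, MeCN, 80 °C; then NaOMe, MeOH, 60 °C (argon); aq HCl
Reagents that add atoms: none
Why: Aryne acyl-alkylation followed by intramolecular aldol condensation: the enolate of 10 attacks the aryne carbon remote from the methoxy group, the aryl anion beside OMe adds to an acetyl group, and the four-membered alkoxide fragments to 11. Methoxide then closes ring R by attack of the hindered aryl methyl ketone enolate on the unhindered aliphatic ketone, and dehydration with enolisation gives the naphthol.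

Step 6
Reactants: 12 7-(benzyloxy)-8-methoxy-3-methylnaphthalen-1-ol
Product: 13 7-(benzyloxy)-4-bromo-8-methoxy-3-methylnaphthalen-1-ol
Conditions: NBS (1.0 equiv), MeCN, −20 °C, dark
Reagents that add atoms: N-bromosuccinimide, O=C1CCC(=O)N1Br
Why: Electrophilic bromination para to the free naphthol hydroxyl (an α-position, also ortho to the methyl group). The free phenol makes ring R far more reactive than the dialkoxy ring Q, which is why bromination precedes benzylation.

Step 7
Reactants: 13 7-(benzyloxy)-4-bromo-8-methoxy-3-methylnaphthalen-1-ol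
Product: 14 4,6-bis(benzyloxy)-1-bromo-5-methoxy-2-methylnaphthalene
Conditions: BnBr, K2CO3, DMF, 50 °C
Reagents that add atoms: benzyl bromide, BrCc1ccccc1
Why: Williamson etherification of the peri-hydrogen-bonded naphthol; the aryl bromide is inert.

Step 8
Reactants: 14 4,6-bis(benzyloxy)-1-bromo-5-methoxy-2-methylnaphthalene
Product: 15 methyl 2-[4,6-bis(benzyloxy)-5-methoxy-2-methylnaphthalen-1-yl]acetate
Conditions: BrZnCH2CO2Me (from BrCH2CO2Me, Zn, THF), Pd[P(t-Bu)3]2 (5 mol %), THF, 60 °C
Reagents that add atoms: bromo(2-methoxy-2-oxoethyl)zinc, COC(=O)C[Zn]Br (made in the flask from methyl bromoacetate, COC(=O)CBr, and zinc)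
Why: Palladium-catalysed α-arylation of an ester by Negishi-type coupling of the aryl bromide with a Reformatsky reagent. The bulky, electron-rich phosphine on zerovalent palladium allows oxidative addition and reductive elimination at the di-ortho-substituted carbon, and the mild zinc enolate tolerates the benzyl ethers; this step forms the future biaryl bond as an sp2–sp3 bond.

Step 9
Reactants: 15 methyl 2-[4,6-bis(benzyloxy)-5-methoxy-2-methylnaphthalen-1-yl]acetate
Product: 16 tert-butyl({2-[4,6-bis(benzyloxy)-5-methoxy-2-methylnaphthalen-1-yl]-1-methoxyethenyl}oxy)dimethylsilane (mixture of double-bond isomers)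
Conditions: LiN(i-Pr)2, THF, −78 °C; TBSCl, DMPU, −78 °C to rt; pentane extraction, cold aq NaHCO3 wash, used crude
Reagents that add atoms: tert-butylchlorodimethylsilane, CC(C)(C)[Si](C)(C)Cl
Why: Ester enolisation and O-silylation give the ketene silyl acetal; the double-bond geometry is irrelevant because this carbon becomes the racemic sp3 centre of 22.

Step 10
Reactants: 17 5-methylbenzene-1,3-diol (orcinol)
Product: 18 2-iodo-5-methylbenzene-1,3-diol
Conditions: I2, NaHCO3, H2O/THF, 0 °C
Reagents that add atoms: iodine, II
Why: Electrophilic iodination of a resorcinol under bicarbonate buffer, conditions that for resorcinols deliver iodine to the position between the two hydroxyls; this places the halogen where the aryne must form.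

Step 11
Reactants: 18 2-iodo-5-methylbenzene-1,3-diol
Product: 19 3-(benzyloxy)-2-iodo-5-methylphenol
Conditions: BnBr (1.0 equiv), K2CO3, acetone, 50 °C
Reagents that add atoms: benzyl bromide, BrCc1ccccc1
Why: Williamson mono-etherification of a symmetrical diol: one equivalent of BnBr should give a statistical mixture from which the mono-ether is separated and the diol recycled.

Step 12
Reactants: 19 3-(benzyloxy)-2-iodo-5-methylphenol
Product: 20 3-(benzyloxy)-2-iodo-5-methylphenyl trifluoromethanesulfonate
Conditions: Tf2O, Et3N, CH2Cl2, −78 to 0 °C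
Reagents that add atoms: trifluoromethanesulfonic anhydride, O=S(=O)(OS(=O)(=O)C(F)(F)F)C(F)(F)F
Why: O-sulfonylation of the phenol sets up an ortho-iodoaryl triflate that releases an aryne on iodine–lithium exchange.

Step 13
Reactants: 20 3-(benzyloxy)-2-iodo-5-methylphenyl trifluoromethanesulfonate (1.5 equiv); 16 tert-butyl({2-[4,6-bis(benzyloxy)-5-methoxy-2-methylnaphthalen-1-yl]-1-methoxyethenyl}oxy)dimethylsilane
Product: 22 5-(benzyloxy)-8-[4,6-bis(benzyloxy)-5-methoxy-2-methylnaphthalen-1-yl]-3-methylbicyclo[4.2.0]octa-1,3,5-trien-7-one (racemic), via silyl methyl acetal 21 (not isolated)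
Conditions: n-BuLi (slow addition), THF, −78 °C; then aq HF, MeCN, 0 °C
Reagents that add atoms: none
Why: Aryne [2+2] cycloaddition with a ketene silyl acetal, then acetal hydrolysis: iodine–lithium exchange and loss of LiOTf give 3-benzyloxy-5-methylbenzyne at −78 °C without fluoride, so the silyl acetal survives. Its nucleophilic carbon attacks the aryne carbon meta to the benzyloxy group and the aryl anion beside that group closes on the oxocarbenium carbon, which puts the masked carbonyl next to the oxygenated carbon; the C8 centre forms as the racemate.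

Step 14
Reactants: 23 ethyne (acetylene)
Product: 26 ethynyloxy(triisopropyl)silane, via lithium acetylide 24 (not isolated), via lithium ethynolate 25 (not isolated)
Conditions: n-BuLi, THF, −78 °C; t-BuOOLi (from t-BuOOH, LiN(SiMe3)2), −78 to 0 °C; TIPSOTf, −78 °C
Reagents that add atoms: tert-butyl hydroperoxide, CC(C)(C)OO; triisopropylsilyl trifluoromethanesulfonate, CC(C)[Si](OS(=O)(=O)C(F)(F)F)(C(C)C)C(C)C
Why: Oxidation of a lithium acetylide by lithium tert-butyl peroxide to the ynolate and O-silylation with a bulky silyl triflate is a known route to siloxyalkynes, applied here to the parent acetylide. The bulky silyl group favours O- over C-silylation and makes the ynol ether isolable.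

Step 15
Reactants: 22 5-(benzyloxy)-8-[4,6-bis(benzyloxy)-5-methoxy-2-methylnaphthalen-1-yl]-3-methylbicyclo[4.2.0]octa-1,3,5-trien-7-one; 26 ethynyloxy(triisopropyl)silane
Product: 29 8-(benzyloxy)-4-[4,6-bis(benzyloxy)-5-methoxy-2-methylnaphthalen-1-yl]-6-methyl-3-[(triisopropylsilyl)oxy]naphthalen-1-ol (racemic axis), via ketene methide 27 (not isolated), via naphthalenone tautomer 28 (not isolated)
Conditions: 26 (4 equiv), hν (300–350 nm, Pyrex), degassed toluene, 20 °C; then 80 °C
Reagents that add atoms: none
Why: Proposed new method: Irradiation should cleave the C(=O)–CH(aryl) bond of 22 by 4π-electrocyclic opening to the o-quinoid ketene methide 27, whose ketene carbon (the future C1 of unit A) is electrophilic and whose aryl-bearing methide carbon (the future C4) is the nucleophilic end of a dienolate-like π system. The CH carbon of ynol ether 26, its nucleophilic terminus, adds to the ketene carbon (bond C1–C2) and the methide carbon closes onto the silyloxy-bearing carbon (bond C3–C4), either as one asynchronous [4+2] event or through a zwitterion whose negative charge sits on the rearomatised diarylmethyl carbon; tautomerisation of naphthalenone 28 gives naphthol 29. The closest known reaction types are the Danheiser benzannulation of cyclobutenone-derived vinylketenes with siloxyalkynes and the Diels–Alder trapping of o-quinoid ketene methides generated from benzocyclobutenones; their combination in one operation is what is new. Ring P closes as a six-membered ring by union of the four-atom ketene methide unit with the two alkyne carbons (formal [4+2]), driven by recovery of the benzene ring. No stereocentre is set, since the C4 centre of 28 disappears on enolisation and the biaryl axis forms as the racemate. The step needs the alkyne to be taken up with CH at the ketene carbon, which the matched polarity of ynol ether and ketene secures, and it needs closure through the methide carbon and not across the ketene C=C bond, which rearomatisation secures because the competing [2+2] adduct would be a dearomatised spiro-cyclobutenone. That competing course, followed by 4π opening and 6π closure, would still give a 1,3-dioxygenated 4-aryl naphthalene but with the silyl group on the C1 oxygen and the free hydroxyl at C3, so the site of the free hydroxyl in 29 has to be established before step 16. Untrapped 27 returns to 22, so an excess of 26, exclusion of protic nucleophiles and room temperature (26 isomerises to a silylketene on strong heating) are the practical requirements.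

Step 16
Reactants: 29 8-(benzyloxy)-4-[4,6-bis(benzyloxy)-5-methoxy-2-methylnaphthalen-1-yl]-6-methyl-3-[(triisopropylsilyl)oxy]naphthalen-1-ol
Product: 30 8-(benzyloxy)-4-[4,6-bis(benzyloxy)-5-methoxy-2-methylnaphthalen-1-yl]-1-methoxy-6-methyl-3-[(triisopropylsilyl)oxy]naphthalene
Conditions: MeI, K2CO3, acetone, 50 °C
Reagents that add atoms: iodomethane, CI
Why: Williamson methylation of the only free hydroxyl; the hindered aryl silyl ether should survive K2CO3 in acetone, and the meta relationship of the two oxygens excludes silyl migration.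

Step 17
Reactants: 30 8-(benzyloxy)-4-[4,6-bis(benzyloxy)-5-methoxy-2-methylnaphthalen-1-yl]-1-methoxy-6-methyl-3-[(triisopropylsilyl)oxy]naphthalene
Product: 31 5-(benzyloxy)-1-[4,6-bis(benzyloxy)-5-methoxy-2-methylnaphthalen-1-yl]-4-methoxy-7-methylnaphthalen-2-ol
Conditions: Bu4NF, THF, 0 °C; aq NH4Cl
Reagents that add atoms: none
Why: Fluoride cleaves the aryl silyl ether through the strong Si–F bond; benzyl and methyl ethers are untouched.

Step 18
Reactants: 31 5-(benzyloxy)-1-[4,6-bis(benzyloxy)-5-methoxy-2-methylnaphthalen-1-yl]-4-methoxy-7-methylnaphthalen-2-ol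
Product: 32 1-(4,6-dihydroxy-5-methoxy-2-methylnaphthalen-1-yl)-4-methoxy-7-methylnaphthalene-2,5-diol
Conditions: H2 (1 atm), Pd/C, EtOAc/MeOH, rt; work-up under argon
Reagents that add atoms: none
Why: Hydrogenolysis of the three benzyl ethers on Pd/C under neutral conditions; methyl ethers and the naphthalene rings are not reduced at 1 atm and room temperature, and the air-sensitive tetrol is released only in the last step.

## Compound list

1 | 4-(benzyloxy)-3-methoxybenzaldehyde | COc1cc(C=O)ccc1OCc1ccccc1 | starting material
2 | 4-(benzyloxy)-3-methoxyphenyl formate | COc1cc(OC=O)ccc1OCc1ccccc1 | intermediate (not isolated)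
3 | 4-(benzyloxy)-3-methoxyphenol | COc1cc(O)ccc1OCc1ccccc1 | intermediate
4 | 4-(benzyloxy)-3-methoxyphenyl propan-2-ylcarbamate | CC(C)NC(=O)Oc1ccc(OCc2ccccc2)c(OC)c1 | intermediate
5 | 4-(benzyloxy)-3-methoxyphenyl [tert-butyl(dimethyl)silyl](propan-2-yl)carbamate | CC(C)N(C(=O)Oc1ccc(OCc2ccccc2)c(OC)c1)[Si](C)(C)C(C)(C)C | intermediate (not isolated)
6 | 4-(benzyloxy)-3-methoxy-2-(trimethylsilyl)phenyl [tert-butyl(dimethyl)silyl](propan-2-yl)carbamate | CC(C)N(C(=O)Oc1ccc(OCc2ccccc2)c(OC)c1[Si](C)(C)C)[Si](C)(C)C(C)(C)C | intermediate (not isolated)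
7 | 4-(benzyloxy)-3-methoxy-2-(trimethylsilyl)phenyl propan-2-ylcarbamate | CC(C)NC(=O)Oc1ccc(OCc2ccccc2)c(OC)c1[Si](C)(C)C | intermediate
8 | 4-(benzyloxy)-3-methoxy-2-(trimethylsilyl)phenol | COc1c(OCc2ccccc2)ccc(O)c1[Si](C)(C)C | intermediate (not isolated)
9 | 4-(benzyloxy)-3-methoxy-2-(trimethylsilyl)phenyl trifluoromethanesulfonate | COc1c(OCc2ccccc2)ccc(OS(=O)(=O)C(F)(F)F)c1[Si](C)(C)C | intermediate
10 | pentane-2,4-dione (acetylacetone) | CC(=O)CC(C)=O | starting material
11 | 1-[2-acetyl-4-(benzyloxy)-3-methoxyphenyl]propan-2-one | CC(=O)Cc1ccc(OCc2ccccc2)c(OC)c1C(C)=O | intermediate (not isolated)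
12 | 7-(benzyloxy)-8-methoxy-3-methylnaphthalen-1-ol | Cc1cc(O)c2c(OC)c(OCc3ccccc3)ccc2c1 | intermediate
13 | 7-(benzyloxy)-4-bromo-8-methoxy-3-methylnaphthalen-1-ol | Cc1cc(O)c2c(OC)c(OCc3ccccc3)ccc2c1Br | intermediate
14 | 4,6-bis(benzyloxy)-1-bromo-5-methoxy-2-methylnaphthalene | Cc1cc(OCc2ccccc2)c2c(OC)c(OCc3ccccc3)ccc2c1Br | intermediate
15 | methyl 2-[4,6-bis(benzyloxy)-5-methoxy-2-methylnaphthalen-1-yl]acetate | COC(=O)Cc1c(C)cc(OCc2ccccc2)c2c(OC)c(OCc3ccccc3)ccc12 | intermediate
16 | tert-butyl({2-[4,6-bis(benzyloxy)-5-methoxy-2-methylnaphthalen-1-yl]-1-methoxyethenyl}oxy)dimethylsilane (mixture of double-bond isomers) | COC(O[Si](C)(C)C(C)(C)C)=Cc1c(C)cc(OCc2ccccc2)c2c(OC)c(OCc3ccccc3)ccc12 | intermediate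
17 | 5-methylbenzene-1,3-diol (orcinol) | Cc1cc(O)cc(O)c1 | starting material
18 | 2-iodo-5-methylbenzene-1,3-diol | Cc1cc(O)c(I)c(O)c1 | intermediate
19 | 3-(benzyloxy)-2-iodo-5-methylphenol | Cc1cc(O)c(I)c(OCc2ccccc2)c1 | intermediate
20 | 3-(benzyloxy)-2-iodo-5-methylphenyl trifluoromethanesulfonate | Cc1cc(OCc2ccccc2)c(I)c(OS(=O)(=O)C(F)(F)F)c1 | intermediate
21 | {[5-(benzyloxy)-8-[4,6-bis(benzyloxy)-5-methoxy-2-methylnaphthalen-1-yl]-7-methoxy-3-methylbicyclo[4.2.0]octa-1,3,5-trien-7-yl]oxy}(tert-butyl)dimethylsilane (racemic, mixture of diastereomers) | COC1(O[Si](C)(C)C(C)(C)C)C(c2c(C)cc(OCc3ccccc3)c3c(OC)c(OCc4ccccc4)ccc23)c2cc(C)cc(OCc3ccccc3)c12 | intermediate (not isolated)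
22 | 5-(benzyloxy)-8-[4,6-bis(benzyloxy)-5-methoxy-2-methylnaphthalen-1-yl]-3-methylbicyclo[4.2.0]octa-1,3,5-trien-7-one (racemic) | O=C1C(c2c(C)cc(OCc3ccccc3)c3c(OC)c(OCc4ccccc4)ccc23)c2cc(C)cc(OCc3ccccc3)c12 | intermediate
23 | ethyne (acetylene) | C#C | starting material
24 | lithium acetylide | [Li+].[C-]#C | intermediate (not isolated)
25 | lithium ethynolate | [Li+].[O-]C#C | intermediate (not isolated)
26 | ethynyloxy(triisopropyl)silane | C#CO[Si](C(C)C)(C(C)C)C(C)C | intermediate
27 | [2-(benzyloxy)-6-{[4,6-bis(benzyloxy)-5-methoxy-2-methylnaphthalen-1-yl]methylidene}-4-methylcyclohexa-2,4-dien-1-ylidene]methanone (geometry of the methylidene bond not defined) | O=C=C1C(OCc2ccccc2)=CC(C)=CC1=Cc1c(C)cc(OCc2ccccc2)c2c(OC)c(OCc3ccccc3)ccc12 | intermediate (not isolated)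
28 | 8-(benzyloxy)-4-[4,6-bis(benzyloxy)-5-methoxy-2-methylnaphthalen-1-yl]-6-methyl-3-[(triisopropylsilyl)oxy]naphthalen-1(4H)-one (racemic) | O=C1C=C(O[Si](C(C)C)(C(C)C)C(C)C)C(c2c(C)cc(OCc3ccccc3)c3c(OC)c(OCc4ccccc4)ccc23)c2cc(C)cc(OCc3ccccc3)c12 | intermediate (not isolated)
29 | 8-(benzyloxy)-4-[4,6-bis(benzyloxy)-5-methoxy-2-methylnaphthalen-1-yl]-6-methyl-3-[(triisopropylsilyl)oxy]naphthalen-1-ol (racemic axis) | Oc1cc(O[Si](C(C)C)(C(C)C)C(C)C)c(-c2c(C)cc(OCc3ccccc3)c3c(OC)c(OCc4ccccc4)ccc23)c2cc(C)cc(OCc3ccccc3)c12 | intermediate
30 | 8-(benzyloxy)-4-[4,6-bis(benzyloxy)-5-methoxy-2-methylnaphthalen-1-yl]-1-methoxy-6-methyl-3-[(triisopropylsilyl)oxy]naphthalene (racemic axis) | COc1cc(O[Si](C(C)C)(C(C)C)C(C)C)c(-c2c(C)cc(OCc3ccccc3)c3c(OC)c(OCc4ccccc4)ccc23)c2cc(C)cc(OCc3ccccc3)c12 | intermediate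
31 | 5-(benzyloxy)-1-[4,6-bis(benzyloxy)-5-methoxy-2-methylnaphthalen-1-yl]-4-methoxy-7-methylnaphthalen-2-ol (racemic axis) | COc1cc(O)c(-c2c(C)cc(OCc3ccccc3)c3c(OC)c(OCc4ccccc4)ccc23)c2cc(C)cc(OCc3ccccc3)c12 | intermediate
32 | 1-(4,6-dihydroxy-5-methoxy-2-methylnaphthalen-1-yl)-4-methoxy-7-methylnaphthalene-2,5-diol (racemic axis) | COc1cc(O)c(-c2c(C)cc(O)c3c(OC)c(O)ccc23)c2cc(C)cc(O)c12 | target

## Step count and least certain steps

Total: 18 steps. Longest linear sequence: 14 steps (steps 1 to 9, 13, 15, 16, 17, 18).

**Step 15 (key step, proposed new method).**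
- What may go wrong: the photochemical ring opening may be inefficient because the naphthalene chromophore of unit B competes for the light, while purely thermal opening would need temperatures at which 26 rearranges to a silylketene. Alkyne uptake across the ketene C=C bond would exchange the silylated and the free oxygen. Reversion or self-reaction of the ketene methide may win when trapping is slow.
- Fallback (known chemistry, from 22 back to 29), forming the same two bonds in two polar steps: NaOMe in MeOH should cleave the four-membered ring of 22 with expulsion of the diarylmethyl carbanion to give methyl 2-(benzyloxy)-6-{[4,6-bis(benzyloxy)-5-methoxy-2-methylnaphthalen-1-yl]methyl}-4-methylbenzoate F1. Lateral deprotonation of F1 with LiN(i-Pr)2 at −78 °C and acylation with N-methoxy-N-methylacetamide (bond C3(A)–C4(A)) gives methyl 2-(benzyloxy)-6-{1-[4,6-bis(benzyloxy)-5-methoxy-2-methylnaphthalen-1-yl]-2-oxopropyl}-4-methylbenzoate F2. KOt-Bu in THF closes ring P by Claisen condensation of the methyl ketone onto the benzoate (bond C1(A)–C2(A)) to 8-(benzyloxy)-4-[4,6-bis(benzyloxy)-5-methoxy-2-methylnaphthalen-1-yl]-6-methylnaphthalene-1,3-diol F3. Silylation with i-Pr3SiCl and imidazole should take the C3(A) hydroxyl, because the C1(A) hydroxyl is held in a hydrogen bond to the peri benzyloxy group, and returns the route to 29.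

**Step 13.**
- What may go wrong: the hindered, aryl-substituted ketene silyl acetal may react with the aryne by hydrogen or silyl transfer instead of ring closure, n-BuLi may attack the triflate at sulfur, and the crude silyl acetal may hydrolyse before use.
- Fallback (from 20, 14 and 26 back to 29), forming the biaryl bond last by cross-coupling: 20 and commercial tert-butyl[(1-methoxyethenyl)oxy]dimethylsilane under the same n-BuLi conditions should give tert-butyl{[5-(benzyloxy)-7-methoxy-3-methylbicyclo[4.2.0]octa-1,3,5-trien-7-yl]oxy}dimethylsilane F4, hydrolysed by aqueous HF to 5-(benzyloxy)-3-methylbicyclo[4.2.0]octa-1,3,5-trien-7-one F5. Ring expansion of F5 with 26 under the conditions of step 15 (the same untested reaction, now on an unhindered substrate) gives 8-(benzyloxy)-6-methyl-3-[(triisopropylsilyl)oxy]naphthalen-1-ol F6. NBS brominates para to the hydroxyl to 8-(benzyloxy)-4-bromo-6-methyl-3-[(triisopropylsilyl)oxy]naphthalen-1-ol F7. Bromide 14 is converted by n-BuLi, B(OMe)3 and aqueous acid into [4,6-bis(benzyloxy)-5-methoxy-2-methylnaphthalen-1-yl]boronic acid F8. Suzuki–Miyaura coupling of F7 with F8 (Pd(OAc)2, 2-dicyclohexylphosphino-2',6'-dimethoxybiphenyl, K3PO4, toluene/H2O, 100 °C) returns to 29.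

**Step 14.**
- What may go wrong: monolithium acetylide may disproportionate to the dilithium species, the ynolate may be silylated on carbon to a silylketene, and the volatile, moisture-sensitive product may be lost on isolation.
- Fallback (from 22 back to 29, with commercial ethynyl(trimethyl)silane in place of 23): the silylated alkyne is lithiated, oxidised and O-silylated as in step 14 to give the less volatile trimethyl({[tri(propan-2-yl)silyl]oxy}ethynyl)silane F9. Ring expansion of 22 with F9 under the conditions of step 15 gives 8-(benzyloxy)-4-[4,6-bis(benzyloxy)-5-methoxy-2-methylnaphthalen-1-yl]-6-methyl-3-[(triisopropylsilyl)oxy]-2-(trimethylsilyl)naphthalen-1-ol F10. Ipso-protodesilylation of the electron-rich aryl silane with CF3CO2H in CH2Cl2 at 0 °C returns to 29.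

**Step 8.**
- What may go wrong: oxidative addition and transmetalation at the di-ortho-substituted bromide may be slow, so that protodebromination and self-condensation of the zinc enolate take over.
- Fallback (from 14 back to 15), replacing the catalytic coupling by an aryllithium acylation: bromine–lithium exchange on 14 (n-BuLi, THF, −78 °C) and addition to dimethyl oxalate gives methyl 2-[4,6-bis(benzyloxy)-5-methoxy-2-methylnaphthalen-1-yl]-2-oxoacetate F11. Ionic hydrogenation of the benzylic ketone (Et3SiH, CF3CO2H, CH2Cl2, 0 °C) should remove the oxygen and give 15.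

## Further compounds

F1 | step 15 | methyl 2-(benzyloxy)-6-{[4,6-bis(benzyloxy)-5-methoxy-2-methylnaphthalen-1-yl]methyl}-4-methylbenzoate | COC(=O)c1c(OCc2ccccc2)cc(C)cc1Cc1c(C)cc(OCc2ccccc2)c2c(OC)c(OCc3ccccc3)ccc12
F2 | step 15 | methyl 2-(benzyloxy)-6-{1-[4,6-bis(benzyloxy)-5-methoxy-2-methylnaphthalen-1-yl]-2-oxopropyl}-4-methylbenzoate (racemic) | COC(=O)c1c(OCc2ccccc2)cc(C)cc1C(C(C)=O)c1c(C)cc(OCc2ccccc2)c2c(OC)c(OCc3ccccc3)ccc12
F3 | step 15 | 8-(benzyloxy)-4-[4,6-bis(benzyloxy)-5-methoxy-2-methylnaphthalen-1-yl]-6-methylnaphthalene-1,3-diol | Oc1cc(O)c(-c2c(C)cc(OCc3ccccc3)c3c(OC)c(OCc4ccccc4)ccc23)c2cc(C)cc(OCc3ccccc3)c12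
F4 | step 13 | tert-butyl{[5-(benzyloxy)-7-methoxy-3-methylbicyclo[4.2.0]octa-1,3,5-trien-7-yl]oxy}dimethylsilane (racemic) | COC1(O[Si](C)(C)C(C)(C)C)Cc2cc(C)cc(OCc3ccccc3)c12
F5 | step 13 | 5-(benzyloxy)-3-methylbicyclo[4.2.0]octa-1,3,5-trien-7-one | O=C1Cc2cc(C)cc(OCc3ccccc3)c12
F6 | step 13 | 8-(benzyloxy)-6-methyl-3-[(triisopropylsilyl)oxy]naphthalen-1-ol | Oc1cc(O[Si](C(C)C)(C(C)C)C(C)C)cc2cc(C)cc(OCc3ccccc3)c12
F7 | step 13 | 8-(benzyloxy)-4-bromo-6-methyl-3-[(triisopropylsilyl)oxy]naphthalen-1-ol | Oc1cc(O[Si](C(C)C)(C(C)C)C(C)C)c(Br)c2cc(C)cc(OCc3ccccc3)c12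
F8 | step 13 | [4,6-bis(benzyloxy)-5-methoxy-2-methylnaphthalen-1-yl]boronic acid | Cc1cc(OCc2ccccc2)c2c(OC)c(OCc3ccccc3)ccc2c1B(O)O
F9 | step 14 | trimethyl({[tri(propan-2-yl)silyl]oxy}ethynyl)silane | C[Si](C)(C)C#CO[Si](C(C)C)(C(C)C)C(C)C
F10 | step 14 | 8-(benzyloxy)-4-[4,6-bis(benzyloxy)-5-methoxy-2-methylnaphthalen-1-yl]-6-methyl-3-[(triisopropylsilyl)oxy]-2-(trimethylsilyl)naphthalen-1-ol (racemic axis) | Oc1c([Si](C)(C)C)c(O[Si](C(C)C)(C(C)C)C(C)C)c(-c2c(C)cc(OCc3ccccc3)c3c(OC)c(OCc4ccccc4)ccc23)c2cc(C)cc(OCc3ccccc3)c12
F11 | step 8 | methyl 2-[4,6-bis(benzyloxy)-5-methoxy-2-methylnaphthalen-1-yl]-2-oxoacetate | COC(=O)C(=O)c1c(C)cc(OCc2ccccc2)c2c(OC)c(OCc3ccccc3)ccc12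
A1 | alternative 1 | methyl 2-[2-acetyl-3-(benzyloxy)-5-methylphenyl]-2-[4,6-bis(benzyloxy)-5-methoxy-2-methylnaphthalen-1-yl]acetate (racemic) | COC(=O)C(c1cc(C)cc(OCc2ccccc2)c1C(C)=O)c1c(C)cc(OCc2ccccc2)c2c(OC)c(OCc3ccccc3)ccc12
A2 | alternative 1 | methyl 2-[4,6-bis(benzyloxy)-5-methoxy-2-methylnaphthalen-1-yl]-3-oxobutanoate (racemic) | COC(=O)C(C(C)=O)c1c(C)cc(OCc2ccccc2)c2c(OC)c(OCc3ccccc3)ccc12
A3 | alternative 1 | 3-(benzyloxy)-5-methyl-2-(trimethylsilyl)phenyl trifluoromethanesulfonate | Cc1cc(OCc2ccccc2)c([Si](C)(C)C)c(OS(=O)(=O)C(F)(F)F)c1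
A4 | alternative 1 | 8-(benzyloxy)-4-[4,6-bis(benzyloxy)-5-methoxy-2-methylnaphthalen-1-yl]-6-methylnaphthalene-1,3-diol | Oc1cc(O)c(-c2c(C)cc(OCc3ccccc3)c3c(OC)c(OCc4ccccc4)ccc23)c2cc(C)cc(OCc3ccccc3)c12
A5 | alternative 2 | 5-[4,6-bis(benzyloxy)-5-methoxy-2-methylnaphthalen-1-yl]-6,8-dihydroxy-3-methyl-3,4-dihydronaphthalen-1(2H)-one (racemic) | O=C1CC(C)Cc2c1c(O)cc(O)c2-c1c(C)cc(OCc2ccccc2)c2c(OC)c(OCc3ccccc3)ccc12
A6 | alternative 2 | 2-{[4,6-bis(benzyloxy)-5-methoxy-2-methylnaphthalen-1-yl]methyl}-7-methyl-7,8-dihydro-4H-chromene-4,5(6H)-dione (racemic) | O=C1C=C(Cc2c(C)cc(OCc3ccccc3)c3c(OC)c(OCc4ccccc4)ccc23)OC2=C1C(=O)CC(C)C2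
A7 | alternative 3 | tert-butyl 6-(benzyloxy)-1-[3,8-bis(benzyloxy)-1-methoxy-6-methylnaphthalen-4-yl]-4-hydroxy-5-methoxy-2-methylnaphthalene-3-carboxylate | CC(C)(C)OC(=O)c1c(C)c(-c2c(OCc3ccccc3)cc(OC)c3c(OCc4ccccc4)cc(C)cc23)c2ccc(OCc3ccccc3)c(OC)c2c1O
A8 | alternative 3 | 6-(benzyloxy)-3-[3,8-bis(benzyloxy)-1-methoxy-6-methylnaphthalen-4-yl]-7-methoxy-2-benzofuran-1(3H)-one (racemic) | O=C1OC(c2c(OCc3ccccc3)cc(OC)c3c(OCc4ccccc4)cc(C)cc23)c2ccc(OCc3ccccc3)c(OC)c12
A9 | alternative 3 | tert-butyl (E)-but-2-enoate | C/C=C/C(=O)OC(C)(C)C
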